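**Assumptions:** the SMILES decodes to the natural (2S)-flavanone, and 5,7-dihydroxychromone (CAS 31721-94-5) is bought as a catalogue compound. The route is a paper design; it has not been run.

## Retrosynthetic overview

1. Target ⇐ buffered fluoride removal of three aryl TBS ethers (no acid, no base, so prenyl groups and C2 are safe).
2. C2–C1' bond and the only stereocentre ⇐ Rh-catalysed enantioselective 1,4-addition of a prenylated B-ring arylboronic acid to an intact 8-prenylchromone (no chalcone, no oxa-Michael closure).
3. 8-Prenyl ⇐ Eu(III)-catalysed para-Claisen–Cope rearrangement of the 5-O-prenyl ether of 5,7-dihydroxychromone, which can only deliver prenyl to C8.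
4. Boronic acid ⇐ 4-bromophenol by ortho-C-prenylation, silylation and Br→Li→B exchange.
5. Ring order: rings A and C are bought fused as the chromone, ring B comes from 4-bromophenol, and no ring is built; the three rings are joined in step 8.

## Route

**Step 1**
Reactants: 1, 5,7-dihydroxy-4H-chromen-4-one
Product: 2, 7-(tert-butyldimethylsilyloxy)-5-hydroxy-4H-chromen-4-one
Conditions: TBSCl (1.05 equiv), imidazole, DMF, 0 °C
Reagents that add atoms: TBSCl, CC(C)(C)[Si](C)(C)Cl
Why: Chemoselective silyl ether formation, because the 7-OH is the acidic, unhindered phenol while the 5-OH is locked in a hydrogen bond to C4=O and does not react with one equivalent of TBSCl.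

**Step 2**
Reactants: 2, 7-(TBSO)-5-hydroxychromone; 3, 3-methylbut-2-en-1-ol (prenol)
Product: 4, 7-(tert-butyldimethylsilyloxy)-5-(3-methylbut-2-enyloxy)-4H-chromen-4-one
Conditions: PPh3, DIAD, THF, 0 °C → rt
Reagents that add atoms: prenol, CC(C)=CCO (C5H9 unit; its oxygen leaves as Ph3P=O)
Why: Mitsunobu etherification O-alkylates the chelated 5-OH by SN2 on the primary allylic alcohol under neutral conditions, which spares the aryl silyl ether and the base-sensitive pyranone that K2CO3/prenyl bromide would endanger.

**Step 3**
Reactants: 4, 7-(TBSO)-5-(prenyloxy)chromone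
Product: 5, 7-(tert-butyldimethylsilyloxy)-5-hydroxy-8-(3-methylbut-2-enyl)-4H-chromen-4-one
Conditions: Eu(fod)3 (10 mol %), NaHCO3, PhCl, 85 °C
Reagents that add atoms: none
Why: Eu(III)-catalysed tandem aromatic Claisen–Cope (para-Claisen) rearrangement, in which the O5/C4=O-chelated ether shifts [3,3] to C6 (the only free ortho carbon) as a reverse-prenyl dienone, a second [3,3] shift moves the group to C8 as a normal prenyl, and tautomerisation restores the chelated 5-OH.

**Step 4**
Reactants: 5, 7-(TBSO)-5-hydroxy-8-prenylchromone
Product: 6, 5,7-bis(tert-butyldimethylsilyloxy)-8-(3-methylbut-2-enyl)-4H-chromen-4-one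
Conditions: TBSOTf, 2,6-lutidine, CH2Cl2, 0 °C; NaHCO3 work-up
Reagents that add atoms: TBSOTf, CC(C)(C)[Si](C)(C)OS(=O)(=O)C(F)(F)F
Why: Silylation of the hydrogen-bonded phenol needs the silyl triflate, and capping it removes the acac-like O5/O4 chelating site that would otherwise bind Rh in step 8 (any reversible O4-silylpyrylium formation is undone on work-up).

**Step 5**
Reactants: 7, 4-bromophenol; 8, 1-bromo-3-methylbut-2-ene (prenyl bromide)
Product: 9, 4-bromo-2-(3-methylbut-2-enyl)phenol
Conditions: NaH (1.1 equiv), toluene, 0 °C → rt; then 8 (1.0 equiv)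
Reagents that add atoms: prenyl bromide, CC(C)=CCBr
Why: Ortho-C-alkylation of a sodium phenoxide in a non-polar solvent, where the tight aggregated ion pair shields oxygen so the ortho carbon attacks the primary allylic bromide (para is blocked by Br), giving the linear prenyl phenol in moderate yield after separation from a little O-ether.

**Step 6**
Reactants: 9, 4-bromo-2-prenylphenol
Product: 10, (4-bromo-2-(3-methylbut-2-enyl)phenoxy)(tert-butyl)dimethylsilane
Conditions: TBSCl, imidazole, DMF, rt
Reagents that add atoms: TBSCl, CC(C)(C)[Si](C)(C)Cl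
Why: Standard phenol silylation, giving a protecting group that tolerates n-BuLi and neutral aqueous Rh catalysis and is removed with the other two at the end.

**Step 7**
Reactants: 10, aryl bromide TBS ether
Product: 11, [4-(tert-butyldimethylsilyloxy)-3-(3-methylbut-2-enyl)phenyl]boronic acid
Conditions: B(OiPr)3 (1.5 equiv) present, n-BuLi (1.1 equiv), THF/toluene, −78 °C → rt; sat. NH4Cl
Reagents that add atoms: triisopropyl borate, CC(C)OB(OC(C)C)OC(C)C (boron); water, O (the two OH oxygens on hydrolysis)
Why: Br/Li exchange with in-situ borate quench, where exchange at −78 °C is much faster than deprotonation of the benzylic/allylic CH2 and immediate trapping stops the aryllithium from acting as a base.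

**Step 8 (key step)**
Reactants: 6, 5,7-bis(TBSO)-8-prenylchromone; 11, arylboronic acid (2.5 equiv)
Product: 12, (2S)-5,7-bis(tert-butyldimethylsilyloxy)-2-[4-(tert-butyldimethylsilyloxy)-3-(3-methylbut-2-enyl)phenyl]-8-(3-methylbut-2-enyl)chroman-4-one
Conditions: [Rh(OH)(cod)]2 (2.5 mol %), (S)-MeO-F12-BIPHEP [the MeO-BIPHEP analogue with P(3,4,5-F3C6H2)2 groups] (5.5 mol %), toluene/H2O 10:1, no added base, 40 °C
Reagents that add atoms: none (the aryl group comes from 11; H at C3 comes from water)
Why: Hayashi–Miyaura Rh(I)-catalysed asymmetric 1,4-addition, in which the aryl-Rh species adds across C2=C3 on the face left open by the electron-poor (S)-biaryl bisphosphine and water protonates the oxa-π-allyl rhodium, setting C2 as S by analogy with (S)-BINAP/Rh giving (S)-3-arylcyclohexanones (same enone face), while base-free conditions suppress retro-oxa-Michael opening and the trisubstituted prenyl alkenes are inert; the sense is checked by chiral HPLC/CD on the first run and the (R)-ligand used if it is opposite.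

**Step 9**
Reactants: 12, tris-TBS flavanone
Product: 13, euchrestaflavanone A, (2S)-5,7-dihydroxy-2-[4-hydroxy-3-(3-methylbut-2-enyl)phenyl]-8-(3-methylbut-2-enyl)chroman-4-one
Conditions: TBAF (3.5 equiv)/AcOH (4 equiv), THF, 0 °C; pH 6 buffer work-up
Reagents that add atoms: none
Why: Fluoride-mediated cleavage of aryl silyl ethers buffered with acetic acid, so no phenoxide or enolate builds up to open ring C by E1cB and racemise C2, and no strong acid is present to cyclise the ortho-prenylphenols to chromans.

## Compound list

1 | 5,7-dihydroxy-4H-chromen-4-one | O=c1ccoc2cc(O)cc(O)c12 | starting material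
2 | 7-(tert-butyldimethylsilyloxy)-5-hydroxy-4H-chromen-4-one | O=c1ccoc2cc(O[Si](C)(C)C(C)(C)C)cc(O)c12 | intermediate
3 | 3-methylbut-2-en-1-ol (prenol) | CC(C)=CCO | starting material
4 | 7-(tert-butyldimethylsilyloxy)-5-(3-methylbut-2-enyloxy)-4H-chromen-4-one | O=c1ccoc2cc(O[Si](C)(C)C(C)(C)C)cc(OCC=C(C)C)c12 | intermediate
5 | 7-(tert-butyldimethylsilyloxy)-5-hydroxy-8-(3-methylbut-2-enyl)-4H-chromen-4-one | O=c1ccoc2c(CC=C(C)C)c(O[Si](C)(C)C(C)(C)C)cc(O)c12 | intermediate
6 | 5,7-bis(tert-butyldimethylsilyloxy)-8-(3-methylbut-2-enyl)-4H-chromen-4-one | O=c1ccoc2c(CC=C(C)C)c(O[Si](C)(C)C(C)(C)C)cc(O[Si](C)(C)C(C)(C)C)c12 | intermediate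
7 | 4-bromophenol | Oc1ccc(Br)cc1 | starting material
8 | 1-bromo-3-methylbut-2-ene (prenyl bromide) | CC(C)=CCBr | starting material
9 | 4-bromo-2-(3-methylbut-2-enyl)phenol | CC(C)=CCc1cc(Br)ccc1O | intermediate
10 | (4-bromo-2-(3-methylbut-2-enyl)phenoxy)(tert-butyl)dimethylsilane | CC(C)=CCc1cc(Br)ccc1O[Si](C)(C)C(C)(C)C | intermediate
11 | [4-(tert-butyldimethylsilyloxy)-3-(3-methylbut-2-enyl)phenyl]boronic acid | CC(C)=CCc1cc(B(O)O)ccc1O[Si](C)(C)C(C)(C)C | intermediate
12 | (2S)-5,7-bis(TBSO)-2-[4-(TBSO)-3-prenylphenyl]-8-prenylchroman-4-one | CC(C)=CCc1cc([C@@H]2CC(=O)c3c(O[Si](C)(C)C(C)(C)C)cc(O[Si](C)(C)C(C)(C)C)c(CC=C(C)C)c3O2)ccc1O[Si](C)(C)C(C)(C)C | intermediate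
13 | euchrestaflavanone A, (2S) | CC(C)=CCc1cc([C@@H]2CC(=O)c3c(O)cc(O)c(CC=C(C)C)c3O2)ccc1O | target

## Summary

Total steps: 9. Longest linear sequence: 6 (steps 1 → 2 → 3 → 4 → 8 → 9); the boronic acid branch is 3 steps (5 → 6 → 7).

Steps most likely to fail, each with a fallback that changes the approach:

1. **Step 8 (asymmetric 1,4-addition).** The 5,7-bis(silyloxy)chromone is an electron-rich acceptor, so conversion may be low, the boronic acid may protodeboronate, the 5-OTBS may be lost, or ee may erode through ring opening. Fallback: drop the conjugate addition and set C2 as a carbinol instead. Make the (R)-β-hydroxy ketone ArCH(OH)CH2C(=O)Ar' by asymmetric aldol or CBS chemistry, using the aldehyde from 10 (Li/DMF) and the ring-A acetophenone. Then close ring C by intramolecular Mitsunobu etherification with inversion to give 2S.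

2. **Step 3 (para-Claisen–Cope).** The rearrangement may stop at the 6-(1,1-dimethylallyl) ortho product, or the bulky 7-OTBS may slow the Cope step. Fallback: install C8 carbon by a different sequence. Make the 7-O-allyl ether of a 5-O-protected chromone, run a thermal aromatic Claisen to C8, then convert allyl to prenyl by cross-metathesis with 2-methyl-2-butene (Grubbs II).

3. **Step 5 (ortho-C-prenylation).** C- versus O-alkylation and over-alkylation limit the yield. Fallback: O-allylate 4-bromophenol, run a thermal Claisen to 2-allyl-4-bromophenol, silylate, then cross-metathesise with 2-methyl-2-butene to reach 10 without any phenoxide C-alkylation.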